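**Retrosynthetic overview**

1. The strategy rests on the 2,3-dihydrofuran rings: in dihydrofuran BC the phenol oxygen O1′ (on C7a′ of ring C) and the benzylic carbon C3′ (on C3a′, carrying CH2OH) are bridged by the single carbon C2′, which carries ring B; dihydrofuran AB (O1, C2 carrying ring A, C3) repeats this pattern on ring B.
2. Key disconnection: O1′–C2′ and C2′–C3′ are cut together, giving the ring C o-quinone methide (released from a 2-(1-tosyl-2-silyloxyethyl)phenol) and the benzylic ylide of an AB sulfonium salt built on C2-symmetric (2R,5R)-2,5-dimethylthiolane.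
3. The AB unit comes from the same (4+1) annulation one round earlier (ring A thiolanium ylide plus ring B quinone methide). Ring B carries its para carbon as a methyl ester, because an aldehyde there would be epoxidised by the ylide; the ester is then taken to CH2OH, CH2Br and the thiolanium salt. Tetrafluoroborates are used so that bromide cannot dealkylate the p-alkoxybenzyl sulfonium ions.
4. Both sulfone phenols come from o-iodophenols: metalation, addition to TBSOCH2CHO, then exchange of the benzylic hydroxyl for p-toluenesulfinate.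
5. Ring order: dihydrofuran AB (step 8), then dihydrofuran BC (step 16); fluoride and hydrogenolysis then free the four hydroxyls.

Key step: step 16

Assumption: the (2R,5R)-thiolane is taken as the antipode that gives 2R and 2′R, by analogy with the sense in which its benzylic ylides transfer the benzylidene carbon to aldehydes; if the sense were the reverse, the (2S,5S)-thiolane from (2R,5R)-hexane-2,5-diol would take its place unchanged in steps 4, 8, 11 and 16.

Abbreviations: TBS = tert-butyldimethylsilyl, Ts = p-toluenesulfonyl, Bn = benzyl.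

**Route**

Step 1
Reactants: 1 (2S,5S)-hexane-2,5-diol
Product: 2 (2S,5S)-hexane-2,5-diyl dimethanesulfonate
Conditions: MsCl, Et3N, CH2Cl2, −20 → 0 °C
Reagents that add atoms: methanesulfonyl chloride, CS(=O)(=O)Cl
Why: O-sulfonylation of both secondary hydroxyls breaks no C–O bond, so both centres should keep the S configuration.

Step 2
Reactants: 2 (2S,5S)-hexane-2,5-diyl dimethanesulfonate
Product: 3 (2R,5R)-2,5-dimethylthiolane
Conditions: Na2S·9H2O, EtOH, rt; distillation
Reagents that add atoms: sodium sulfide, [Na+].[Na+].[S-2]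
Why: Double SN2 displacement by sulfide (intermolecular, then 5-exo-tet) inverts both centres, so the (2S,5S)-dimesylate should give the (2R,5R)-thiolane.

Step 3
Reactants: 4 4-(benzyloxy)-3-methoxybenzyl alcohol
Product: 5 4-(benzyloxy)-3-methoxybenzyl bromide
Conditions: PBr3, Et2O, 0 °C; used directly
Reagents that add atoms: phosphorus tribromide, BrP(Br)Br
Why: Substitution of an electron-rich benzylic alcohol by bromide with PBr3 is standard and the aryl benzyl ether is inert at 0 °C.

Step 4
Reactants: 5 4-(benzyloxy)-3-methoxybenzyl bromide; 3 (2R,5R)-2,5-dimethylthiolane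
Product: 6 (2R,5R)-1-[4-(benzyloxy)-3-methoxybenzyl]-2,5-dimethylthiolanium tetrafluoroborate
Conditions: AgBF4, CH2Cl2, 0 °C → rt, dark; filtration, precipitation from Et2O
Reagents that add atoms: silver tetrafluoroborate, [Ag+].F[B-](F)(F)F
Why: S-alkylation of the thioether, made irreversible by precipitation of AgBr, should give a salt with a non-nucleophilic counter-ion, and the C2 symmetry of the thiolane makes its two lone pairs equivalent so that only one sulfonium stereoisomer can form.

Step 5
Reactants: 7 methyl vanillate (methyl 4-hydroxy-3-methoxybenzoate)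
Product: 8 methyl 5-iodovanillate (methyl 4-hydroxy-3-iodo-5-methoxybenzoate)
Conditions: NIS, TFA (cat.), MeCN, rt
Reagents that add atoms: N-iodosuccinimide, O=C1CCC(=O)N1I
Why: Electrophilic aromatic iodination should occur at C5, the only position ortho to the hydroxyl and meta to the ester.

Step 6
Reactants: 8 methyl 5-iodovanillate; 9 (tert-butyldimethylsilyloxy)acetaldehyde
Product: 11 methyl 4-hydroxy-3-[1-hydroxy-2-(TBSO)ethyl]-5-methoxybenzoate (racemic), via arylmagnesium phenoxide 10 (not isolated)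
Conditions: MeMgCl (1 equiv), LiCl, THF, −30 °C; i-PrMgCl (1.1 equiv), −30 °C; 9, −30 → 0 °C; AcOH then aq. NH4Cl, cold
Reagents that add atoms: none
Why: Deprotonation of the phenol followed by iodine–magnesium exchange, an established magnesiation of unprotected iodophenols that esters tolerate at low temperature, gives a Grignard reagent that adds to the aldehyde; the carbinol centre is racemic, which is harmless because this carbon becomes planar in step 8.

Step 7
Reactants: 11 methyl 4-hydroxy-3-[1-hydroxy-2-(TBSO)ethyl]-5-methoxybenzoate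
Product: 12 methyl 4-hydroxy-3-methoxy-5-[2-(TBSO)-1-tosylethyl]benzoate (racemic)
Conditions: p-TolSO2H (1.5 equiv), 4 Å sieves, CH2Cl2, rt
Reagents that add atoms: p-toluenesulfinic acid, Cc1ccc(cc1)S(=O)O
Why: Acid-mediated substitution of an ortho-hydroxybenzylic alcohol by sulfinate through sulfur is the standard preparation of 2-(1-sulfonylalkyl)phenols, and the weak acid in aprotic medium should spare the primary silyl ether.

Step 8
Reactants: 6 (2R,5R)-1-[4-(benzyloxy)-3-methoxybenzyl]-2,5-dimethylthiolanium tetrafluoroborate; 12 methyl 4-hydroxy-3-methoxy-5-[2-(TBSO)-1-tosylethyl]benzoate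
Product: 16 methyl (2R,3S)-2-[4-(benzyloxy)-3-methoxyphenyl]-7-methoxy-3-(TBSOCH2)-2,3-dihydrobenzofuran-5-carboxylate, via o-quinone methide 13 (not isolated), via sulfonium ylide 14 (not isolated), via betaine 15 (not isolated)
Conditions: Cs2CO3 (3 equiv), MeCN–CH2Cl2, 0 °C → rt
Reagents that add atoms: none
Why: Formal (4+1) annulation of an o-quinone methide with a sulfonium ylide, in which carbonate releases 13 from 12 by loss of sulfinate and 14 from 6, conjugate addition gives betaine 15 and 5-exo-tet displacement of the thiolane by the phenoxide closes dihydrofuran AB; C2 is set by the ylide face left open by the C2-symmetric thiolane, C3 by the preference for trans closure, and the ester, unlike an aldehyde, is inert to the ylide.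

Step 9
Reactants: 16 methyl (2R,3S)-2-[4-(benzyloxy)-3-methoxyphenyl]-7-methoxy-3-(TBSOCH2)-2,3-dihydrobenzofuran-5-carboxylate
Product: 17 [(2R,3S)-2-[4-(benzyloxy)-3-methoxyphenyl]-7-methoxy-3-(TBSOCH2)-2,3-dihydrobenzofuran-5-yl]methanol
Conditions: LiAlH4, THF, 0 °C; aq. NaOH work-up
Reagents that add atoms: none
Why: Hydride reduction of the aryl ester to the benzylic alcohol should leave the silyl ether, the benzyl ether and both stereocentres untouched.

Step 10
Reactants: 17 [(2R,3S)-2-[4-(benzyloxy)-3-methoxyphenyl]-7-methoxy-3-(TBSOCH2)-2,3-dihydrobenzofuran-5-yl]methanol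
Product: 18 (2R,3S)-2-[4-(benzyloxy)-3-methoxyphenyl]-5-(bromomethyl)-7-methoxy-3-(TBSOCH2)-2,3-dihydrobenzofuran
Conditions: CBr4, PPh3, 2,6-lutidine (cat.), CH2Cl2, 0 °C; rapid filtration through silica, used directly
Reagents that add atoms: carbon tetrabromide, BrC(Br)(Br)Br
Why: The Appel reaction converts the primary benzylic alcohol into the bromide under neutral conditions that the silyl ether and the acid-sensitive 2-aryl dihydrofuran tolerate.

Step 11
Reactants: 18 (2R,3S)-2-[4-(benzyloxy)-3-methoxyphenyl]-5-(bromomethyl)-7-methoxy-3-(TBSOCH2)-2,3-dihydrobenzofuran; 3 (2R,5R)-2,5-dimethylthiolane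
Product: 19 (2R,5R)-1-{[(2R,3S)-2-[4-(benzyloxy)-3-methoxyphenyl]-7-methoxy-3-(TBSOCH2)-2,3-dihydrobenzofuran-5-yl]methyl}-2,5-dimethylthiolanium tetrafluoroborate
Conditions: 3 (2 equiv), AgBF4 (1.05 equiv), CH2Cl2, −20 °C → rt, dark; filtration, trituration with Et2O
Reagents that add atoms: silver tetrafluoroborate, [Ag+].F[B-](F)(F)F
Why: The same S-alkylation as in step 4, where excess sulfide intercepts the reactive p-alkoxybenzyl electrophile and AgBr precipitation prevents reversal.

Step 12
Reactants: 20 dihydroconiferyl alcohol (4-(3-hydroxypropyl)-2-methoxyphenol)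
Product: 21 4-(3-hydroxypropyl)-2-iodo-6-methoxyphenol
Conditions: NaI, NaOH, aq. NaOCl (slow addition), MeOH, 0 °C
Reagents that add atoms: sodium iodide, [Na+].[I-]
Why: Iodination of the phenoxide by hypoiodite formed in situ should go ortho to the phenoxide oxygen, the strongest director, since the para position is blocked.

Step 13
Reactants: 21 4-(3-hydroxypropyl)-2-iodo-6-methoxyphenol
Product: 22 2-iodo-6-methoxy-4-[3-(TBSO)propyl]phenol
Conditions: TBSCl (1.05 equiv), imidazole, CH2Cl2, 0 °C
Reagents that add atoms: tert-butyldimethylsilyl chloride, CC(C)(C)[Si](C)(C)Cl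
Why: Silylation should be selective for the unhindered primary alcohol over the phenol, which is flanked by iodine and methoxy.

Step 14
Reactants: 22 2-iodo-6-methoxy-4-[3-(TBSO)propyl]phenol; 9 (tert-butyldimethylsilyloxy)acetaldehyde
Product: 24 2-[1-hydroxy-2-(TBSO)ethyl]-6-methoxy-4-[3-(TBSO)propyl]phenol (racemic), via dilithiated phenol 23 (not isolated)
Conditions: n-BuLi (2.2 equiv), THF, −78 °C; 9, −78 °C; AcOH then aq. NH4Cl at −78 °C
Reagents that add atoms: none
Why: Two equivalents of n-BuLi deprotonate the phenol and effect fast iodine–lithium exchange, and the o-lithiophenoxide adds to the aldehyde; the cold acidic quench guards against silyl migration between the vicinal oxygens.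

Step 15
Reactants: 24 2-[1-hydroxy-2-(TBSO)ethyl]-6-methoxy-4-[3-(TBSO)propyl]phenol
Product: 25 2-methoxy-6-[2-(TBSO)-1-tosylethyl]-4-[3-(TBSO)propyl]phenol (racemic)
Conditions: p-TolSO2H (1.5 equiv), 4 Å sieves, CH2Cl2, 0 °C → rt
Reagents that add atoms: p-toluenesulfinic acid, Cc1ccc(cc1)S(=O)O
Why: The same sulfinate-for-hydroxyl exchange as in step 7, here on an electron-rich ring that should ionise more readily, so milder exposure of the two silyl ethers suffices.

Step 16
Reactants: 19 AB thiolanium tetrafluoroborate; 25 2-methoxy-6-[2-(TBSO)-1-tosylethyl]-4-[3-(TBSO)propyl]phenol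
Product: 29 O-benzyl tris-O-TBS target, via o-quinone methide 26 (not isolated), via sulfonium ylide 27 (not isolated), via betaine 28 (not isolated)
Conditions: 25 (1.5 equiv), Cs2CO3 (3–4 equiv), MeCN–CH2Cl2, 0 °C → rt
Reagents that add atoms: none
Why: Cs2CO3 deprotonates phenol 25, whose phenoxide expels p-toluenesulfinate to give o-quinone methide 26, and deprotonates 19 to the semi-stabilised benzylic ylide 27; the ylide carbon adds to the exocyclic carbon of 26 in a conjugate addition that rearomatises ring C and forms C2′–C3′, and the phenoxide of betaine 28 then displaces the thiolane at C2′ with inversion, forming O1′–C2′. The closest known reaction type is the formal (4+1) annulation of sulfonium ylides with o-quinone methides released from 2-(1-sulfonylalkyl)phenols by carbonate bases, which gives trans-2,3-dihydrobenzofurans. Dihydrofuran BC closes by 5-exo-tet substitution. C2′ is controlled by the C2-symmetric (2R,5R)-thiolane, whose methyl groups shield one face of the ylide carbon as in benzylidene transfer to aldehydes, and C3′ is controlled relative to C2′ by closure through the betaine rotamer that places ring B and CH2OTBS anti; the exocyclic carbon of 26 is planar, so the racemic sulfone centre of 25 is irrelevant. The step needs C-attack of the ylide on 26 to outrun O-benzylation of the phenoxide by 19 and tautomerisation of 26, which the fast sulfinate loss from the electron-rich phenoxide and the excess of 25 should secure, and it needs reagent control to override the existing C2/C3 centres, which their position para across ring B from the ylide carbon makes likely. The silyl ethers, the benzyl ether and dihydrofuran AB are inert to carbonate at room temperature.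

Step 17
Reactants: 29 O-benzyl tris-O-TBS target
Product: 30 O-benzyl target (triol)
Conditions: TBAF (4 equiv), THF, 0 °C → rt
Reagents that add atoms: none
Why: Fluoride cleaves the three primary silyl ethers while the ring A phenol is still benzylated, so no phenoxide para to C2 can open dihydrofuran AB under the basic conditions.

Step 18
Reactants: 30 O-benzyl target (triol)
Product: 31 target, (2R,3S,2′R,3′S) as in the given SMILES
Conditions: H2 (1 atm), 10% Pd/C, EtOAc–MeOH, rt; stopped after one equivalent of H2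
Reagents that add atoms: none
Why: Hydrogenolysis of the aryl benzyl ether over Pd/C is much faster than that of the cyclic benzylic C2–O and C2′–O bonds, so the phenol should be freed with all four stereocentres intact.

**Compound list**

1 | (2S,5S)-hexane-2,5-diol | C[C@H](O)CC[C@H](C)O | starting material
2 | (2S,5S)-hexane-2,5-diyl dimethanesulfonate | C[C@H](OS(C)(=O)=O)CC[C@H](C)OS(C)(=O)=O | intermediate
3 | (2R,5R)-2,5-dimethylthiolane | C[C@@H]1CC[C@@H](C)S1 | intermediate
4 | 4-(benzyloxy)-3-methoxybenzyl alcohol | COc1cc(CO)ccc1OCc1ccccc1 | starting material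
5 | 4-(benzyloxy)-3-methoxybenzyl bromide | COc1cc(CBr)ccc1OCc1ccccc1 | intermediate
6 | ring A salt, (2R,5R)-1-[4-(benzyloxy)-3-methoxybenzyl]-2,5-dimethylthiolanium tetrafluoroborate | COc1cc(C[S+]2[C@H](C)CC[C@H]2C)ccc1OCc1ccccc1.F[B-](F)(F)F | intermediate
7 | methyl vanillate | COC(=O)c1ccc(O)c(OC)c1 | starting material
8 | methyl 5-iodovanillate | COC(=O)c1cc(I)c(O)c(OC)c1 | intermediate
9 | (tert-butyldimethylsilyloxy)acetaldehyde | CC(C)(C)[Si](C)(C)OCC=O | starting material
10 | arylmagnesium phenoxide, methyl 3-(chloromagnesio)-4-(chloromagnesiooxy)-5-methoxybenzoate | COC(=O)c1cc([Mg]Cl)c(O[Mg]Cl)c(OC)c1 | intermediate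
11 | ring B carbinol, methyl 4-hydroxy-3-[1-hydroxy-2-(TBSO)ethyl]-5-methoxybenzoate (racemic) | COC(=O)c1cc(OC)c(O)c(C(O)CO[Si](C)(C)C(C)(C)C)c1 | intermediate
12 | ring B sulfone phenol, methyl 4-hydroxy-3-methoxy-5-[2-(TBSO)-1-tosylethyl]benzoate (racemic) | COC(=O)c1cc(OC)c(O)c(C(CO[Si](C)(C)C(C)(C)C)S(=O)(=O)c2ccc(C)cc2)c1 | intermediate
13 | ring B o-quinone methide, 6-[2-(TBSO)ethylidene]-2-methoxy-4-(methoxycarbonyl)cyclohexa-2,4-dien-1-one | COC(=O)C1=CC(=CCO[Si](C)(C)C(C)(C)C)C(=O)C(OC)=C1 | intermediate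
14 | ring A sulfonium ylide of 6 | COc1cc([CH-][S+]2[C@H](C)CC[C@H]2C)ccc1OCc1ccccc1 | intermediate
15 | AB betaine, ring B phenoxide carrying CH(CH2OTBS)–CH(ring A)–thiolanium | COC(=O)c1cc(OC)c([O-])c(c1)[C@@H](CO[Si](C)(C)C(C)(C)C)[C@@H](c1ccc(OCc2ccccc2)c(OC)c1)[S+]1[C@H](C)CC[C@H]1C | intermediate
16 | AB ester, methyl (2R,3S)-2-[4-(benzyloxy)-3-methoxyphenyl]-7-methoxy-3-(TBSOCH2)-2,3-dihydrobenzofuran-5-carboxylate | COc1cc([C@@H]2Oc3c(OC)cc(C(=O)OC)cc3[C@H]2CO[Si](C)(C)C(C)(C)C)ccc1OCc1ccccc1 | intermediate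
17 | AB benzylic alcohol, (2R,3S), 5-CH2OH | COc1cc([C@@H]2Oc3c(OC)cc(CO)cc3[C@H]2CO[Si](C)(C)C(C)(C)C)ccc1OCc1ccccc1 | intermediate
18 | AB benzylic bromide, (2R,3S), 5-CH2Br | COc1cc([C@@H]2Oc3c(OC)cc(CBr)cc3[C@H]2CO[Si](C)(C)C(C)(C)C)ccc1OCc1ccccc1 | intermediate
19 | AB thiolanium tetrafluoroborate, (2R,3S) dihydrobenzofuran with 5-CH2–S+ of (2R,5R)-2,5-dimethylthiolane | COc1cc([C@@H]2Oc3c(OC)cc(C[S+]4[C@H](C)CC[C@H]4C)cc3[C@H]2CO[Si](C)(C)C(C)(C)C)ccc1OCc1ccccc1.F[B-](F)(F)F | intermediate
20 | dihydroconiferyl alcohol | COc1cc(CCCO)ccc1O | starting material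
21 | 4-(3-hydroxypropyl)-2-iodo-6-methoxyphenol | COc1cc(CCCO)cc(I)c1O | intermediate
22 | 2-iodo-6-methoxy-4-[3-(TBSO)propyl]phenol | COc1cc(CCCO[Si](C)(C)C(C)(C)C)cc(I)c1O | intermediate
23 | dilithiated phenol, lithium 2-lithio-6-methoxy-4-[3-(TBSO)propyl]phenoxide | COc1cc(CCCO[Si](C)(C)C(C)(C)C)cc([Li])c1O[Li] | intermediate
24 | ring C carbinol, 2-[1-hydroxy-2-(TBSO)ethyl]-6-methoxy-4-[3-(TBSO)propyl]phenol (racemic) | COc1cc(CCCO[Si](C)(C)C(C)(C)C)cc(C(O)CO[Si](C)(C)C(C)(C)C)c1O | intermediate
25 | ring C sulfone phenol, 2-methoxy-6-[2-(TBSO)-1-tosylethyl]-4-[3-(TBSO)propyl]phenol (racemic) | COc1cc(CCCO[Si](C)(C)C(C)(C)C)cc(C(CO[Si](C)(C)C(C)(C)C)S(=O)(=O)c2ccc(C)cc2)c1O | intermediate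
26 | ring C o-quinone methide, 6-[2-(TBSO)ethylidene]-2-methoxy-4-[3-(TBSO)propyl]cyclohexa-2,4-dien-1-one | COC1=CC(CCCO[Si](C)(C)C(C)(C)C)=CC(=CCO[Si](C)(C)C(C)(C)C)C1=O | intermediate
27 | AB sulfonium ylide of 19 | COc1cc([C@@H]2Oc3c(OC)cc([CH-][S+]4[C@H](C)CC[C@H]4C)cc3[C@H]2CO[Si](C)(C)C(C)(C)C)ccc1OCc1ccccc1 | intermediate
28 | ABC betaine, ring C phenoxide carrying CH(CH2OTBS)–CH(AB unit)–thiolanium | COc1cc(CCCO[Si](C)(C)C(C)(C)C)cc(c1[O-])[C@@H](CO[Si](C)(C)C(C)(C)C)[C@@H](c1cc(OC)c2O[C@@H](c3ccc(OCc4ccccc4)c(OC)c3)[C@H](CO[Si](C)(C)C(C)(C)C)c2c1)[S+]1[C@H](C)CC[C@H]1C | intermediate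
29 | O-benzyl tris-O-TBS target, (2R,3S,2′R,3′S) | COc1cc([C@@H]2Oc3c(OC)cc([C@@H]4Oc5c(OC)cc(CCCO[Si](C)(C)C(C)(C)C)cc5[C@H]4CO[Si](C)(C)C(C)(C)C)cc3[C@H]2CO[Si](C)(C)C(C)(C)C)ccc1OCc1ccccc1 | intermediate
30 | O-benzyl target (triol), (2R,3S,2′R,3′S) | COc1cc([C@@H]2Oc3c(OC)cc([C@@H]4Oc5c(OC)cc(CCCO)cc5[C@H]4CO)cc3[C@H]2CO)ccc1OCc1ccccc1 | intermediate
31 | CNP0599161.1, (2R,3S,2′R,3′S) | COc1cc([C@@H]2Oc3c(OC)cc([C@@H]4Oc5c(OC)cc(CCCO)cc5[C@H]4CO)cc3[C@H]2CO)ccc1O | target

**Step count**

Total steps: 18. Longest linear sequence: 10 steps (steps 5, 6, 7, 8, 9, 10, 11, 16, 17, 18; the line from diol 1 through steps 1, 2, 4 and 8 is equally long).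

**Steps most likely to fail, with fallbacks**

1. Step 16.
   - What may go wrong: quinone methide 26 has hydrogens on the carbon next to its exocyclic double bond and may tautomerise to the 2-alkenylphenol or oligomerise before the hindered thiolanium ylide adds. The phenoxide of 25 may be O-benzylated by the ionisation-prone salt 19. Facial control by the thiolane may be incomplete, giving C2′/C3′ diastereomers.
   - Fallback (sets out from bromide 18 and iodophenol 22, comes back at triol 30): dihydrofuran BC would be closed by carbenoid C–H insertion instead. O-Alkylation of 22 with 18 (K2CO3, DMF) should give the aryl benzylic ether F1. Palladium-catalysed coupling of its aryl iodide with the Reformatsky reagent BrZnCH2CO2t-Bu (Pd(dba)2, P(t-Bu)3, THF) should give the tert-butyl arylacetate F2, and diazo transfer (4-acetamidobenzenesulfonyl azide, DBU, MeCN) the aryldiazoacetate F3. Intramolecular insertion of the rhodium carbenoid into the ring B–CH2–O C–H bond should give the cis-dihydrobenzofuran ester F4; the catalyst is the chiral dirhodium carboxylate Rh2(S-PTTL)4, dirhodium tetrakis[N-phthaloyl-(S)-tert-leucinate], or its enantiomer, whichever delivers 2′R, in toluene at low temperature. Epimerisation at C3′ through the ester enolate (t-BuOK cat., THF) should give the trans ester F5, and LiAlH4 the C3′ carbinol F6, which the conditions of step 17 convert into 30.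

2. Step 8.
   - What may go wrong: the para ester slows loss of sulfinate from the phenoxide of 12, so O-alkylation of the long-lived phenoxide by salt 6 and decay of the ylide may outrun the annulation.
   - Fallback (sets out from salt 6 and aldehyde 9, comes back at alcohol 17): ring B would be carried as an electronically neutral aryl bromide and its benzylic carbon introduced after the annulation. Purchased 4-bromo-2-methoxyphenol F7 is iodinated as in step 12 to 4-bromo-2-iodo-6-methoxyphenol F8. Iodine-selective magnesiation and addition to 9 as in step 6 should give the bromo carbinol F9, and p-toluenesulfinic acid as in step 7 the bromo sulfone phenol F10. Annulation with 6 under the conditions of step 8 should give the 5-bromo dihydrobenzofuran F11. Bromine–lithium exchange (n-BuLi, THF, −78 °C) and DMF should give the AB aldehyde F12, which NaBH4 in MeOH reduces to 17.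

3. Step 7.
   - What may go wrong: ionisation of the benzylic carbinol is retarded by the para ester and the neighbouring silyloxy group; forcing it with stronger acid invites loss of the silyl group and a 1,2-hydride shift towards the arylacetaldehyde.
   - Fallback (sets out from carbinol 11, comes back at ester 16): the quinone methide would be released by fluoride instead of from a sulfone, so no acid is needed. Silylation of the phenol (TBSCl, imidazole, DMF, 0 °C) should give the aryl silyl ether F13, and acetylation (Ac2O, pyridine, DMAP) the benzylic acetate F14. Treating F14 and salt 6 with CsF and Cs2CO3 in MeCN should cleave the aryl silyl ether selectively; the phenoxide expels acetate to give the same quinone methide 13, which ylide 14 intercepts to give 16.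

**Further compounds**

F1 | step 16 | aryl benzylic ether of 22 with the AB benzylic carbon of 18 | COc1cc([C@@H]2Oc3c(OC)cc(COc4c(I)cc(CCCO[Si](C)(C)C(C)(C)C)cc4OC)cc3[C@H]2CO[Si](C)(C)C(C)(C)C)ccc1OCc1ccccc1
F2 | step 16 | tert-butyl arylacetate (CH2CO2t-Bu in place of iodine in F1) | COc1cc([C@@H]2Oc3c(OC)cc(COc4c(CC(=O)OC(C)(C)C)cc(CCCO[Si](C)(C)C(C)(C)C)cc4OC)cc3[C@H]2CO[Si](C)(C)C(C)(C)C)ccc1OCc1ccccc1
F3 | step 16 | tert-butyl aryldiazoacetate | COc1cc([C@@H]2Oc3c(OC)cc(COc4c(C(=[N+]=[N-])C(=O)OC(C)(C)C)cc(CCCO[Si](C)(C)C(C)(C)C)cc4OC)cc3[C@H]2CO[Si](C)(C)C(C)(C)C)ccc1OCc1ccccc1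
F4 | step 16 | cis-2′,3′ dihydrobenzofuran BC tert-butyl ester (C2′ as in the target, C3′ epimeric) | COc1cc([C@@H]2Oc3c(OC)cc([C@@H]4Oc5c(OC)cc(CCCO[Si](C)(C)C(C)(C)C)cc5[C@@H]4C(=O)OC(C)(C)C)cc3[C@H]2CO[Si](C)(C)C(C)(C)C)ccc1OCc1ccccc1
F5 | step 16 | trans-2′,3′ dihydrobenzofuran BC tert-butyl ester | COc1cc([C@@H]2Oc3c(OC)cc([C@@H]4Oc5c(OC)cc(CCCO[Si](C)(C)C(C)(C)C)cc5[C@H]4C(=O)OC(C)(C)C)cc3[C@H]2CO[Si](C)(C)C(C)(C)C)ccc1OCc1ccccc1
F6 | step 16 | O-benzyl bis-O-TBS target with free C3′ CH2OH | COc1cc([C@@H]2Oc3c(OC)cc([C@@H]4Oc5c(OC)cc(CCCO[Si](C)(C)C(C)(C)C)cc5[C@H]4CO)cc3[C@H]2CO[Si](C)(C)C(C)(C)C)ccc1OCc1ccccc1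
F7 | step 8 | 4-bromo-2-methoxyphenol (purchased) | COc1cc(Br)ccc1O
F8 | step 8 | 4-bromo-2-iodo-6-methoxyphenol | COc1cc(Br)cc(I)c1O
F9 | step 8 | 4-bromo-2-[1-hydroxy-2-(TBSO)ethyl]-6-methoxyphenol (racemic) | COc1cc(Br)cc(C(O)CO[Si](C)(C)C(C)(C)C)c1O
F10 | step 8 | 4-bromo-2-methoxy-6-[2-(TBSO)-1-tosylethyl]phenol (racemic) | COc1cc(Br)cc(C(CO[Si](C)(C)C(C)(C)C)S(=O)(=O)c2ccc(C)cc2)c1O
F11 | step 8 | (2R,3S)-2-[4-(benzyloxy)-3-methoxyphenyl]-5-bromo-7-methoxy-3-(TBSOCH2)-2,3-dihydrobenzofuran | COc1cc([C@@H]2Oc3c(OC)cc(Br)cc3[C@H]2CO[Si](C)(C)C(C)(C)C)ccc1OCc1ccccc1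
F12 | step 8 | (2R,3S)-2-[4-(benzyloxy)-3-methoxyphenyl]-7-methoxy-3-(TBSOCH2)-2,3-dihydrobenzofuran-5-carbaldehyde | COc1cc([C@@H]2Oc3c(OC)cc(C=O)cc3[C@H]2CO[Si](C)(C)C(C)(C)C)ccc1OCc1ccccc1
F13 | step 7 | methyl 4-(TBSO)-3-[1-hydroxy-2-(TBSO)ethyl]-5-methoxybenzoate (racemic) | COC(=O)c1cc(OC)c(O[Si](C)(C)C(C)(C)C)c(C(O)CO[Si](C)(C)C(C)(C)C)c1
F14 | step 7 | methyl 3-[1-acetoxy-2-(TBSO)ethyl]-4-(TBSO)-5-methoxybenzoate (racemic) | COC(=O)c1cc(OC)c(O[Si](C)(C)C(C)(C)C)c(C(OC(C)=O)CO[Si](C)(C)C(C)(C)C)c1
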